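A small charge of Ly, 10 mol% on Ez, starts the chains, but in this flask Eb is charged equal to Ez, so the first question is how fast Eb removes Ez. In delta, Ez and Qo together stand at 53.0% of the charge after 6.00 min, close to the 50.0% that a one-for-one loss to Eb leaves.

| flask | Ez | Eb | Ly | remark | time |
|---|---|---|---|---|---|
| delta | 0.82 M | 0.41 M | 10 mol% | run made earlier |  |
| theta | 0.82 M | 1.6 M | 10 mol% | run made earlier |  |
| flask | 0.82 M | 0.820 M | 10 mol% |  | 1.0 h |

| run | time / min | Qo / % | Ez / % |
|---|---|---|---|
| delta | 6.00 | 9 | 44 |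
| delta | 8.00 | 15 | 40 |
| delta | 12.0 | 19 | 31 |
| delta | 20.0 | 32 | 17 |
| delta | 30.0 | 40 | 11 |
| delta | 50.0 | 42 | 4 |
| delta | 80.0 | 42 | 1 |
| theta | 4.00 | 1 | 7 |
| theta | 12.0 | 2 | 1 |
| theta | 20.0 | 3 | 0 |
| theta | 30.0 | 2 | 3 |
| theta | 40.0 | 1 | 0 |
| theta | 60.0 | 0 | 1 |
| theta | 80.0 | 2 | 3 |

(each reading ± 1.5 percentage points)

* average number of monomer units in a chain (chains begun, living or dead) at 1.0 h
* part of the Ez that has reacted at 1.0 h

- the average divides the monomer in chains by the number of chains begun, living and dead together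
- the earlier runs do not show the number of chains; that part of a forecast is a guess

Theta, with Eb at 1.95 times Ez, keeps a fraction 7% of Ez at 4.00 min. The closed form of the second-order rate turns that one reading into τ = 1.89 min, the time in which equal charges of Eb and Ez, left to themselves, halve each other. With equal charges and no other loss, the fraction left is then one over one plus t/τ.

Can growth compete? Delta's Ez falls from 17% to 4% between 20.0 min and 50.0 min, which I read as a growth time of 20.7 min. The ratio τ to growth time, a selectivity factor, is 0.0912, so with Eb at its full charge and growth as read in delta, Eb takes Ez about ten times as fast as growth does.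

How much Ez is left at 1.0 h? With Eb as the one loss, τ leaves a fraction 3.06%, so Eb by itself takes 96.9%, and I put c at that or above. The runs do not show the chain count, so I reckon no dp.

The forecast puts dp at 2.2, “which is partly a guess”, and c at 98%.

The flask gives dp 3.11 and c 99.9%.

    Ly + Qo → Ly.Qo (k = 0.00110 M⁻¹ s⁻¹)
    Ry → Uv (k = 3.40 × 10⁻⁴ s⁻¹)
    Ez + Ly → Ry + Qo (k = 0.00173 M⁻¹ s⁻¹)
    Ez + Ry → Qo + Ry, rate k4*[Ry]*[Ez] (k = 0.0297 M⁻¹ s⁻¹)
    Eb + Ez → Eb.Ez (k = 0.0113 M⁻¹ s⁻¹)

In the flask τ puts Eb at 24.0% of its charge at 0.100 h, and 24.8% stands there. At 1.00 h τ gives 3.06%, but Eb stands at 10.7%, and Qo with Ly.Qo holds 10.6% of the Ez charged. For the neighbour with 25 mol% of Ly, charged with the same Eb and Ez, τ gives 3.06% too, but its Eb stands at 18.0% and its dp at 2.00. In the flask the half-life of Eb by Eb + Ez with Ez as charged is 1.2 min, far shorter than the 22 h it has reached at 1.00 h, when Ez is down to 0.0952% of its charge.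

The runs are calculated for an exercise, noise included.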